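**Plan**

- Retrosynthesis: the C7 hydroxyl and the side-chain hydroxyl are traced back to one aryl–Si–O bridge, and ring A is then cut at C4a–C8a, C5–C6 and C7–C8 into three alkynes.
- Enabling feature: ring A is fused to the pyran and carries four contiguous substituents (C4a–CH2, C8a–O1, C8–alkyl, C7–OH). O1 can therefore be an ynol ether oxygen, and the side-chain oxygen can hold a silicon-bound ethynyl group that ends up on C7.
- The triyne is cut at the ynol C–O bond (alcohol plus trichloroethylene), at the C(sp)–CH2 bond (acetylide plus 2,2-dimethyloxetane) and at the Si–O bond.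
- Forward order: ring B is completed first (O-prenylation, then Claisen shift to C5'), then C3 is set, then the ynol ether and the tether are added. One step then closes the pyran, ring A and a seven-membered siloxane; oxidation of C–Si and desilylation finish the route.
- Stereochemistry: the only stereocentre, C3 (R), comes from alkylation of the arylacetyl imide of (R)-4-benzyl-1,3-oxazolidin-2-one and is not touched afterwards.

Key step: step 15

Assumption: 2,2-dimethyloxetane (20), 3-bromo-1-(trimethylsilyl)prop-1-yne (13) and (R)-4-benzyl-1,3-oxazolidin-2-one (10) are taken as purchasable. The ring B phenols are carried as triisopropylsilyl ethers, which tolerate the basic steps better than tert-butyldimethylsilyl ethers.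

Abbreviations in names: Ar = 5-(2-methylbut-3-en-2-yl)-2,4-bis(triisopropylsilyloxy)phenyl; TIPS = triisopropylsilyl.

**Route**

Step 1
Reactants: 1 2,4-dihydroxyphenylacetic acid
Product: 2 allyl (2,4-dihydroxyphenyl)acetate
Conditions: allyl bromide, KHCO3, DMF, rt
Reagents that add atoms: allyl bromide, C=CCBr
Why: Carboxylate O-alkylation; hydrogencarbonate deprotonates only the carboxylic acid, so the phenols stay free and the acid is masked as an ester that can later be removed under neutral conditions.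

Step 2
Reactants: 2 allyl (2,4-dihydroxyphenyl)acetate; 3 1-bromo-3-methylbut-2-ene
Product: 4 allyl [2-hydroxy-4-(3-methylbut-2-enyloxy)phenyl]acetate
Conditions: 3 (1.0 equiv), K2CO3 (1.1 equiv), acetone, rt
Reagents that add atoms: none
Why: Williamson etherification with the bromide as limiting reagent should favour the unhindered 4-hydroxyl over the 2-hydroxyl, which is flanked by the acetate arm and hydrogen-bonded to its carbonyl; any 2-O and bis-ether is removed by chromatography.

Step 3
Reactants: 4 allyl [2-hydroxy-4-(3-methylbut-2-enyloxy)phenyl]acetate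
Product: 5 allyl [4-(3-methylbut-2-enyloxy)-2-(triisopropylsilyloxy)phenyl]acetate
Conditions: TIPSCl, imidazole, DMF, rt
Reagents that add atoms: triisopropylsilyl chloride, CC(C)[Si](Cl)(C(C)C)C(C)C
Why: Standard imidazole-mediated phenol silylation; the bulky silyl ether also blocks C3 sterically for the next step.

Step 4
Reactants: 5 allyl [4-(3-methylbut-2-enyloxy)-2-(triisopropylsilyloxy)phenyl]acetate
Product: 7 allyl [4-hydroxy-5-(2-methylbut-3-en-2-yl)-2-(triisopropylsilyloxy)phenyl]acetate, via ortho-dienone 6 (not isolated)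
Conditions: PhNEt2, 190 °C, argon
Reagents that add atoms: none
Why: Aromatic Claisen rearrangement of an aryl prenyl ether delivers the inverted 1,1-dimethylallyl group to an ortho carbon, and C5 should be preferred because C3 is wedged between two oxygen substituents, one of them a TIPS ether; the basic solvent suppresses acid-induced cyclisation of the product.

Step 5
Reactants: 7 allyl [4-hydroxy-5-(2-methylbut-3-en-2-yl)-2-(triisopropylsilyloxy)phenyl]acetate
Product: 8 allyl Ar-acetate
Conditions: TIPSOTf, 2,6-lutidine, CH2Cl2, 0 °C to rt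
Reagents that add atoms: triisopropylsilyl triflate, CC(C)[Si](OS(=O)(=O)C(F)(F)F)(C(C)C)C(C)C
Why: Silylation with the silyl triflate is used because the phenol sits next to a quaternary carbon and the chloride would be too slow.

Step 6
Reactants: 8 allyl Ar-acetate
Product: 9 Ar-acetic acid
Conditions: Pd(PPh3)4 (5 mol %), morpholine, THF, rt; citric acid work-up
Reagents that add atoms: none
Why: Tsuji–Trost deallylation by zerovalent palladium frees the acid under neutral conditions that leave the base-labile aryl silyl ethers and the hindered vinyl group alone.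

Step 7
Reactants: 9 Ar-acetic acid; 10 (R)-4-benzyl-1,3-oxazolidin-2-one
Product: 12 (4R)-4-benzyl-3-(Ar-acetyl)-1,3-oxazolidin-2-one, via pivalic mixed anhydride 11 (not isolated)
Conditions: t-BuCOCl, Et3N, THF, −20 °C; then 10, LiCl, rt
Reagents that add atoms: none
Why: N-acylation of the oxazolidinone through the mixed pivalic anhydride with LiCl activation is the usual mild way to arylacetyl imides and avoids strong base.

Step 8
Reactants: 12 (4R)-4-benzyl-3-(Ar-acetyl)-1,3-oxazolidin-2-one; 13 3-bromo-1-(trimethylsilyl)prop-1-yne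
Product: 15 (4R)-4-benzyl-3-[(2R)-2-Ar-5-(trimethylsilyl)pent-4-ynoyl]-1,3-oxazolidin-2-one, via sodium Z-enolate 14 (not isolated)
Conditions: NaN(SiMe3)2, THF, −78 °C; then 13, −78 to −40 °C
Reagents that add atoms: none
Why: Evans asymmetric alkylation, in which the chelated Z-enolate is attacked by the propargylic bromide on the face opposite the benzyl group of the (R)-auxiliary, which sets the new centre as R (the aryl group outranks the propargyl arm); the C-silyl cap prevents allene formation and protects the alkyne C–H for step 11.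

Step 9
Reactants: 15 (4R)-4-benzyl-3-[(2R)-2-Ar-5-(trimethylsilyl)pent-4-ynoyl]-1,3-oxazolidin-2-one
Product: 16 (2R)-2-Ar-5-(trimethylsilyl)pent-4-yn-1-ol
Conditions: LiBH4, Et2O, H2O (1 equiv), 0 °C
Reagents that add atoms: none
Why: Reductive cleavage of the imide with LiBH4 gives the primary alcohol without epimerising the benzylic centre and returns the auxiliary.

Step 10
Reactants: 16 (2R)-2-Ar-5-(trimethylsilyl)pent-4-yn-1-ol; 17 trichloroethylene
Product: 19 (E)-1,2-dichlorovinyl ether of 16, via potassium alkoxide 18 (not isolated)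
Conditions: KH (2.2 equiv), THF, 0 °C (short); then 17, −50 °C to rt
Reagents that add atoms: none
Why: Base-induced elimination of trichloroethylene to dichloroacetylene followed by anti addition of the alkoxide is the standard entry to dichlorovinyl ethers; the alkoxide is kept cold and used at once to limit silyl transfer from the alkyne or from the aryl ethers.

Step 11
Reactants: 19 (E)-1,2-dichlorovinyl ether of 16; 20 2,2-dimethyloxetane
Product: 22 6-{[(2R)-2-Ar-5-(trimethylsilyl)pent-4-yn-1-yl]oxy}-2-methylhex-5-yn-2-ol, via lithium alkoxyacetylide 21 (not isolated)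
Conditions: n-BuLi (2.3 equiv), THF, −78 to −40 °C; then BF3·OEt2, 20, −78 °C; NaHCO3 quench, Et3N-treated silica
Reagents that add atoms: none
Why: Elimination and chlorine–lithium exchange turn the dichlorovinyl ether into the lithium alkoxyacetylide, and its BF3-promoted SN2 attack at the unsubstituted C4 of the oxetane (as in the well-known epoxide openings by lithium alkoxyacetylides) installs the CH2CH2C(CH3)2OH arm in one operation.

Step 12
Reactants: 22 6-{[(2R)-2-Ar-5-(trimethylsilyl)pent-4-yn-1-yl]oxy}-2-methylhex-5-yn-2-ol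
Product: 23 6-{[(2R)-2-Ar-pent-4-yn-1-yl]oxy}-2-methylhex-5-yn-2-ol
Conditions: K2CO3 (0.5 equiv), MeOH, 0 °C to rt, short
Reagents that add atoms: none
Why: Methanolysis of the alkynyl C–Si bond is fast under mild carbonate, the ynol ether is stable to base, and the hindered aryl TIPS ethers should survive the short exposure.

Step 13
Reactants: 24 dichlorodiisopropylsilane
Product: 25 chloro(ethynyl)diisopropylsilane
Conditions: HC≡CMgBr (1.0 equiv, THF), −78 °C to rt; distillation
Reagents that add atoms: ethynylmagnesium bromide, C#C[Mg]Br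
Why: Grignard substitution at silicon stops after one chloride because the two isopropyl groups slow the second displacement.

Step 14
Reactants: 23 6-{[(2R)-2-Ar-pent-4-yn-1-yl]oxy}-2-methylhex-5-yn-2-ol; 25 chloro(ethynyl)diisopropylsilane
Product: 26 ethynyl(diisopropyl)silyl ether of 23 (triyne)
Conditions: 25 (1.5 equiv), imidazole, DMAP (cat.), DMF, rt to 40 °C
Reagents that add atoms: none
Why: Nucleophile-catalysed O-silylation of the tertiary alcohol, feasible because the linear ethynyl group makes this chlorosilane much less hindered than TIPSCl, while the buffered medium protects the ynol ether.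

Step 15
Reactants: 26 ethynyl(diisopropyl)silyl ether of 23 (triyne)
Product: 27 (3R)-3-Ar-chroman bridged C7–Si(iPr)2–O–C(CH3)2–CH2–CH2–C8 (seven-membered oxasilepine fused to ring A)
Conditions: [Rh(cod)2]BF4 (10 mol %), rac-BINAP (10 mol %), CH2Cl2, rt, slow addition to 0.005 M
Reagents that add atoms: none
Why: The cationic monovalent rhodium centre should bind the ynol ether and the propargylic alkyne, which the O1–C2–C3–C4 chain holds in a 1,7 relation, and couple them oxidatively to a trivalent rhodacyclopentadiene; this forms C4a–C8a and closes the pyran as the six-membered ring fused to the metallacycle. The silicon-bound ethynyl group, delivered by the O–Si tether, then inserts and reductive elimination forms C7–C8 and C5–C6, which closes ring A by [2+2+2] cycloaddition and, in the same event, the seven-membered siloxane by annulation across C7–C8, helped by the gem-dimethyl and gem-diisopropyl groups. The closest known reactions are rhodium- and cobalt-catalysed cyclotrimerisations of fully tethered triynes, of ynol-ether- or ynamide-linked diynes and of alkynes tethered through diisopropylsilyl ethers. No stereocentre is formed and C3 lies outside the reacting atoms, so its R configuration is carried over. The step needs regiocontrol, which the two tethers fix completely (oxygen on C8a, silicon on C7, the alkyl arm on C8 between them), and it needs intramolecular insertion to beat oligomerisation, which high dilution and slow addition should secure; the vinyl group on ring B is hindered and has no allylic hydrogen, so it should stay out of the catalysis.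

Step 16
Reactants: 27 (3R)-3-Ar-chroman bridged C7–Si(iPr)2–O–C(CH3)2–CH2–CH2–C8
Product: 29 (3R)-3-Ar-8-(3-hydroxy-3-methylbutyl)chroman-7-ol, via cyclic aryloxysilane 28 (not isolated)
Conditions: KF, KHCO3, 30 % H2O2, THF/MeOH (1:1), 45 °C
Reagents that add atoms: hydrogen peroxide, OO
Why: Tamao–Fleming oxidation, in which fluoride-assisted attack of hydroperoxide on the alkoxysilane triggers 1,2-migration of the aryl group from silicon to oxygen with retention of position, and solvolysis of the resulting Si–O bonds frees the C7 phenol and the tertiary alcohol together; partial loss of TIPS here is harmless because step 17 removes both groups.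

Step 17
Reactants: 29 (3R)-3-Ar-8-(3-hydroxy-3-methylbutyl)chroman-7-ol
Product: 30 (3R)-3-[2,4-dihydroxy-5-(2-methylbut-3-en-2-yl)phenyl]-8-(3-hydroxy-3-methylbutyl)chroman-7-ol (CNP0420388.1)
Conditions: Bu4NF, THF, 0 °C to rt; NH4Cl work-up
Reagents that add atoms: none
Why: Fluoride cleavage of aryl silyl ethers is fast and avoids acid, which could close a chroman from the tertiary alcohol or cyclise the phenol onto the vinyl group, and it avoids hydrogenation, which would reduce the alkene.

**Compound list**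

1 | 2,4-dihydroxyphenylacetic acid | OC(=O)Cc1ccc(O)cc1O | starting material
2 | allyl (2,4-dihydroxyphenyl)acetate | C=CCOC(=O)Cc1ccc(O)cc1O | intermediate
3 | 1-bromo-3-methylbut-2-ene | CC(C)=CCBr | starting material
4 | allyl [2-hydroxy-4-(3-methylbut-2-enyloxy)phenyl]acetate | C=CCOC(=O)Cc1ccc(OCC=C(C)C)cc1O | intermediate
5 | allyl [4-(3-methylbut-2-enyloxy)-2-(triisopropylsilyloxy)phenyl]acetate | C=CCOC(=O)Cc1ccc(OCC=C(C)C)cc1O[Si](C(C)C)(C(C)C)C(C)C | intermediate
6 | ortho-dienone from the [3,3] shift: allyl [5-(2-methylbut-3-en-2-yl)-4-oxo-2-(triisopropylsilyloxy)cyclohexa-1,5-dienyl]acetate | C=CCOC(=O)CC1=CC(C(C)(C)C=C)C(=O)C=C1O[Si](C(C)C)(C(C)C)C(C)C | intermediate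
7 | allyl [4-hydroxy-5-(2-methylbut-3-en-2-yl)-2-(triisopropylsilyloxy)phenyl]acetate | C=CCOC(=O)Cc1cc(C(C)(C)C=C)c(O)cc1O[Si](C(C)C)(C(C)C)C(C)C | intermediate
8 | allyl [5-(2-methylbut-3-en-2-yl)-2,4-bis(triisopropylsilyloxy)phenyl]acetate | C=CCOC(=O)Cc1cc(C(C)(C)C=C)c(O[Si](C(C)C)(C(C)C)C(C)C)cc1O[Si](C(C)C)(C(C)C)C(C)C | intermediate
9 | [5-(2-methylbut-3-en-2-yl)-2,4-bis(triisopropylsilyloxy)phenyl]acetic acid | OC(=O)Cc1cc(C(C)(C)C=C)c(O[Si](C(C)C)(C(C)C)C(C)C)cc1O[Si](C(C)C)(C(C)C)C(C)C | intermediate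
10 | (R)-4-benzyl-1,3-oxazolidin-2-one | O=C1N[C@H](Cc2ccccc2)CO1 | starting material
11 | mixed anhydride of 9 and pivalic acid | CC(C)(C)C(=O)OC(=O)Cc1cc(C(C)(C)C=C)c(O[Si](C(C)C)(C(C)C)C(C)C)cc1O[Si](C(C)C)(C(C)C)C(C)C | intermediate
12 | (4R)-4-benzyl-3-(Ar-acetyl)-1,3-oxazolidin-2-one | O=C1OC[C@@H](Cc2ccccc2)N1C(=O)Cc1cc(C(C)(C)C=C)c(O[Si](C(C)C)(C(C)C)C(C)C)cc1O[Si](C(C)C)(C(C)C)C(C)C | intermediate
13 | 3-bromo-1-(trimethylsilyl)prop-1-yne | C[Si](C)(C)C#CCBr | starting material
14 | sodium (Z)-enolate of 12 | [Na+].[O-]/C(=C\c1cc(C(C)(C)C=C)c(O[Si](C(C)C)(C(C)C)C(C)C)cc1O[Si](C(C)C)(C(C)C)C(C)C)N1[C@H](Cc2ccccc2)COC1=O | intermediate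
15 | (4R)-4-benzyl-3-[(2R)-2-Ar-5-(trimethylsilyl)pent-4-ynoyl]-1,3-oxazolidin-2-one | O=C1OC[C@@H](Cc2ccccc2)N1C(=O)[C@H](CC#C[Si](C)(C)C)c1cc(C(C)(C)C=C)c(O[Si](C(C)C)(C(C)C)C(C)C)cc1O[Si](C(C)C)(C(C)C)C(C)C | intermediate
16 | (2R)-2-Ar-5-(trimethylsilyl)pent-4-yn-1-ol | OC[C@H](CC#C[Si](C)(C)C)c1cc(C(C)(C)C=C)c(O[Si](C(C)C)(C(C)C)C(C)C)cc1O[Si](C(C)C)(C(C)C)C(C)C | intermediate
17 | trichloroethylene | ClC=C(Cl)Cl | starting material
18 | potassium alkoxide of 16 | [K+].[O-]C[C@H](CC#C[Si](C)(C)C)c1cc(C(C)(C)C=C)c(O[Si](C(C)C)(C(C)C)C(C)C)cc1O[Si](C(C)C)(C(C)C)C(C)C | intermediate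
19 | (E)-1,2-dichlorovinyl ether of 16 | Cl/C=C(/Cl)OC[C@H](CC#C[Si](C)(C)C)c1cc(C(C)(C)C=C)c(O[Si](C(C)C)(C(C)C)C(C)C)cc1O[Si](C(C)C)(C(C)C)C(C)C | intermediate
20 | 2,2-dimethyloxetane | CC1(C)CCO1 | starting material
21 | lithium alkoxyacetylide from 19 | [Li+].[C-]#COC[C@H](CC#C[Si](C)(C)C)c1cc(C(C)(C)C=C)c(O[Si](C(C)C)(C(C)C)C(C)C)cc1O[Si](C(C)C)(C(C)C)C(C)C | intermediate
22 | 6-{[(2R)-2-Ar-5-(trimethylsilyl)pent-4-yn-1-yl]oxy}-2-methylhex-5-yn-2-ol | CC(C)(O)CCC#COC[C@H](CC#C[Si](C)(C)C)c1cc(C(C)(C)C=C)c(O[Si](C(C)C)(C(C)C)C(C)C)cc1O[Si](C(C)C)(C(C)C)C(C)C | intermediate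
23 | 6-{[(2R)-2-Ar-pent-4-yn-1-yl]oxy}-2-methylhex-5-yn-2-ol | CC(C)(O)CCC#COC[C@H](CC#C)c1cc(C(C)(C)C=C)c(O[Si](C(C)C)(C(C)C)C(C)C)cc1O[Si](C(C)C)(C(C)C)C(C)C | intermediate
24 | dichlorodiisopropylsilane | CC(C)[Si](Cl)(Cl)C(C)C | starting material
25 | chloro(ethynyl)diisopropylsilane | C#C[Si](Cl)(C(C)C)C(C)C | intermediate
26 | ethynyl(diisopropyl)silyl ether of 23 (triyne) | C#C[Si](C(C)C)(C(C)C)OC(C)(C)CCC#COC[C@H](CC#C)c1cc(C(C)(C)C=C)c(O[Si](C(C)C)(C(C)C)C(C)C)cc1O[Si](C(C)C)(C(C)C)C(C)C | intermediate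
27 | (3R)-3-Ar-chroman bridged C7–Si(iPr)2–O–C(CH3)2–CH2–CH2–C8 | C=CC(C)(C)c1cc([C@@H]2COc3c(ccc4c3CCC(C)(C)O[Si]4(C(C)C)C(C)C)C2)c(O[Si](C(C)C)(C(C)C)C(C)C)cc1O[Si](C(C)C)(C(C)C)C(C)C | intermediate
28 | cyclic aryloxy(alkoxy)diisopropylsilane, C7–O–Si(iPr)2–O–C(CH3)2–CH2–CH2–C8 | C=CC(C)(C)c1cc([C@@H]2COc3c(ccc4O[Si](C(C)C)(C(C)C)OC(C)(C)CCc34)C2)c(O[Si](C(C)C)(C(C)C)C(C)C)cc1O[Si](C(C)C)(C(C)C)C(C)C | intermediate
29 | (3R)-3-Ar-8-(3-hydroxy-3-methylbutyl)chroman-7-ol | C=CC(C)(C)c1cc([C@@H]2COc3c(ccc(O)c3CCC(C)(C)O)C2)c(O[Si](C(C)C)(C(C)C)C(C)C)cc1O[Si](C(C)C)(C(C)C)C(C)C | intermediate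
30 | (3R)-3-[2,4-dihydroxy-5-(2-methylbut-3-en-2-yl)phenyl]-8-(3-hydroxy-3-methylbutyl)chroman-7-ol | C=CC(C)(C)c1cc([C@@H]2COc3c(ccc(O)c3CCC(C)(C)O)C2)c(O)cc1O | target

**Step count**

Total steps: 17. Longest linear sequence: 16 steps (steps 1–12 and 14–17, from 1 to 30); step 13 is a one-step branch that makes the silylating agent.

**Steps most likely to fail**

1. Step 15. Closure of the seven-membered siloxane may be too slow, so that the rhodacycle formed from the ynol ether and the propargylic alkyne is intercepted by a second molecule and oligomers form; the Lewis-acidic cationic catalyst may also hydrate the ynol ether. The fallback moves the silicon tether to a propargylic oxygen, so that a five-membered siloxane closes, and builds the side chain afterwards.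
 - It sets out from 19: the acetylide 21 (n-BuLi) is trapped with paraformaldehyde to give the 3-alkoxyprop-2-yn-1-ol F1.
 - K2CO3 in MeOH removes the C-silyl group to give the diyne alcohol F2, and silylation with 25 (imidazole, CH2Cl2) gives the triyne F3.
 - The same rhodium catalyst should then give the isoflavan F4, whose C7 and C8 are joined through Si(iPr)2–O–CH2.
 - KF, KHCO3 and H2O2 give the 7-hydroxy-8-hydroxymethyl isoflavan F5, and Boc2O with iPr2NEt gives its aryl tert-butyl carbonate F6.
 - The lithium enolate of tert-butyl acetate (made with LiN(iPr)2) triggers carbonate transfer and elimination to an ortho-quinone methide and adds to it, giving the tert-butyl 3-arylpropanoate F7.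
 - Excess MeMgBr converts the ester into the tertiary alcohol, and the route is rejoined at 29.

2. Step 11. Under BF3 activation the tertiary C–O bond of the oxetane may ionise (attack at the wrong carbon or elimination to an alkenol), and the Lewis acid may degrade the ynol ether before the alkoxide is quenched. The fallback replaces the Lewis-acid opening by an SN2 alkylation of the same acetylide.
 - 3-Methylbutane-1,3-diol is iodinated at the primary position (I2, PPh3, imidazole) to give 4-iodo-2-methylbutan-2-ol F8, which is capped with Me3SiCl and imidazole as the silyl ether F9.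
 - Starting from 19, the acetylide 21 is alkylated with F9 in THF/DMPU to give the doubly silylated ynol ether F10.
 - K2CO3 in MeOH removes the C-silyl and the O-silyl group together, and the route is rejoined at 23.

3. Step 16. Attack of hydroperoxide on the crowded diisopropyl(tert-alkoxy)silicon may be slow, so that fluoride-induced protodesilylation at C7 competes and the phenol is lost. The fallback changes the substrate so that oxidation needs no fluoride.
 - Et2SiCl2 and HC≡CMgBr give chloro(diethyl)ethynylsilane F11.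
 - Starting from 23, silylation with F11 gives the diethylsilyl triyne F12, and the conditions of step 15 should give the diethyl siloxane F13.
 - KHCO3 and H2O2 in THF/MeOH at rt oxidise the less hindered silicon, and the route is rejoined at 29.

**Further compounds**

F1 | step 15 | 3-{[(2R)-2-Ar-5-(trimethylsilyl)pent-4-yn-1-yl]oxy}prop-2-yn-1-ol | OCC#COC[C@H](CC#C[Si](C)(C)C)c1cc(C(C)(C)C=C)c(O[Si](C(C)C)(C(C)C)C(C)C)cc1O[Si](C(C)C)(C(C)C)C(C)C
F2 | step 15 | 3-{[(2R)-2-Ar-pent-4-yn-1-yl]oxy}prop-2-yn-1-ol | OCC#COC[C@H](CC#C)c1cc(C(C)(C)C=C)c(O[Si](C(C)C)(C(C)C)C(C)C)cc1O[Si](C(C)C)(C(C)C)C(C)C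
F3 | step 15 | ethynyl(diisopropyl)silyl ether of F2 | C#C[Si](C(C)C)(C(C)C)OCC#COC[C@H](CC#C)c1cc(C(C)(C)C=C)c(O[Si](C(C)C)(C(C)C)C(C)C)cc1O[Si](C(C)C)(C(C)C)C(C)C
F4 | step 15 | (3R)-3-Ar-chroman bridged C7–Si(iPr)2–O–CH2–C8 | C=CC(C)(C)c1cc([C@@H]2COc3c(ccc4c3CO[Si]4(C(C)C)C(C)C)C2)c(O[Si](C(C)C)(C(C)C)C(C)C)cc1O[Si](C(C)C)(C(C)C)C(C)C
F5 | step 15 | (3R)-3-Ar-8-(hydroxymethyl)chroman-7-ol | C=CC(C)(C)c1cc([C@@H]2COc3c(ccc(O)c3CO)C2)c(O[Si](C(C)C)(C(C)C)C(C)C)cc1O[Si](C(C)C)(C(C)C)C(C)C
F6 | step 15 | tert-butyl carbonate of the C7 phenol of F5 | C=CC(C)(C)c1cc([C@@H]2COc3c(ccc(OC(=O)OC(C)(C)C)c3CO)C2)c(O[Si](C(C)C)(C(C)C)C(C)C)cc1O[Si](C(C)C)(C(C)C)C(C)C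
F7 | step 15 | tert-butyl 3-[(3R)-3-Ar-7-hydroxychroman-8-yl]propanoate | C=CC(C)(C)c1cc([C@@H]2COc3c(ccc(O)c3CCC(=O)OC(C)(C)C)C2)c(O[Si](C(C)C)(C(C)C)C(C)C)cc1O[Si](C(C)C)(C(C)C)C(C)C
F8 | step 11 | 4-iodo-2-methylbutan-2-ol | CC(C)(O)CCI
F9 | step 11 | (4-iodo-2-methylbutan-2-yl)oxytrimethylsilane | CC(C)(CCI)O[Si](C)(C)C
F10 | step 11 | trimethylsilyl ether of 22 | C[Si](C)(C)OC(C)(C)CCC#COC[C@H](CC#C[Si](C)(C)C)c1cc(C(C)(C)C=C)c(O[Si](C(C)C)(C(C)C)C(C)C)cc1O[Si](C(C)C)(C(C)C)C(C)C
F11 | step 16 | chloro(diethyl)ethynylsilane | C#C[Si](Cl)(CC)CC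
F12 | step 16 | ethynyl(diethyl)silyl ether of 23 | C#C[Si](CC)(CC)OC(C)(C)CCC#COC[C@H](CC#C)c1cc(C(C)(C)C=C)c(O[Si](C(C)C)(C(C)C)C(C)C)cc1O[Si](C(C)C)(C(C)C)C(C)C
F13 | step 16 | (3R)-3-Ar-chroman bridged C7–SiEt2–O–C(CH3)2–CH2–CH2–C8 | C=CC(C)(C)c1cc([C@@H]2COc3c(ccc4c3CCC(C)(C)O[Si]4(CC)CC)C2)c(O[Si](C(C)C)(C(C)C)C(C)C)cc1O[Si](C(C)C)(C(C)C)C(C)C
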